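**Retrosynthetic overview**
- The depside ester C(=O)–O bond is cut last. It joins ring A (2,4-dihydroxy-6-propylbenzoyl, carried as its bis-benzyl ether) to the C1' oxygen of ring B (methyl 4-hydroxy-2-methoxy-6-propylbenzoate).
- The strategy rests on ring B: a resorcinol whose two oxygens differ (acylated O at C1', methyl ether at C3'), with the methoxycarbonyl group at C4' and the propyl group at C5'. This 1-hydroxy-3-alkoxy-4-ester-5-alkyl pattern is what a vinylketene/alkoxyalkyne benzannulation delivers.
- Ring B is the only ring built, from two open-chain pieces: methyl 2-diazo-4-methylidene-3-oxoheptanoate and methoxyethyne. The new bonds are C1'–C2' and C3'–C4' in the (2+2) step and C1'–C6' in the 6π closure.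
- The diazo keto ester comes from 2-methylidenepentanoic acid by crossed Claisen condensation with methyl acetate and diazo transfer; methoxyethyne comes from 2-chloro-1,1-dimethoxyethane.
- Ring A is bought as 5-propylresorcinol and carried through formylation, benzylation and oxidation; esterification and hydrogenolysis finish the route.

Key step: step 5

Remark: the target has no stereocentre. Ring B positions are primed: C1' carries the depside oxygen, C3' the methoxy group, C4' the methoxycarbonyl group, C5' the propyl group.

**Step 1**
Reactants: 1 2-methylidenepentanoic acid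
Product: 2 2-methylidenepentanoyl chloride
Conditions: (COCl)2 (1.2 equiv), DMF (cat.), CH2Cl2, 0 °C to rt; volatiles removed, short-path distillation
Reagents that add atoms: oxalyl chloride, ClC(=O)C(Cl)=O
Why: DMF-catalysed acid chloride formation proceeds under mild conditions that should leave the 1,1-disubstituted alkene untouched.

**Step 2**
Reactants: 2 2-methylidenepentanoyl chloride; 3 methyl acetate
Product: 5 methyl 4-methylidene-3-oxoheptanoate, via lithium enolate of methyl acetate 4 (not isolated)
Conditions: LiN(SiMe3)2 (2.2 equiv), 3 (2.2 equiv), THF, −78 °C; then 2, −78 °C; aqueous NH4Cl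
Reagents that add atoms: none
Why: In this crossed Claisen condensation the hard lithium ester enolate should add to the acyl chloride carbonyl at −78 °C faster than to the alkene, and the second equivalent of enolate holds the product as its chelated enolate until the quench.

**Step 3**
Reactants: 5 methyl 4-methylidene-3-oxoheptanoate
Product: 6 methyl 2-diazo-4-methylidene-3-oxoheptanoate
Conditions: 4-acetamidobenzenesulfonyl azide (1.1 equiv), Et3N (1.5 equiv), MeCN, 0 °C to rt
Reagents that add atoms: 4-acetamidobenzenesulfonyl azide, CC(=O)Nc1ccc(cc1)S(=O)(=O)N=[N+]=[N-]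
Why: Regitz diazo transfer to the doubly activated methylene of a β-keto ester is fast, and the product can no longer enolise, which should stabilise the α-methylene ketone.

**Step 4**
Reactants: 7 2-chloro-1,1-dimethoxyethane (chloroacetaldehyde dimethyl acetal)
Product: 9 methoxyethyne, via sodium methoxyethynide 8 (not isolated)
Conditions: NaNH2 (3.1 equiv), liquid NH3, −33 °C; NH3 evaporated; saturated aqueous NaCl, −20 °C; distilled into a −78 °C receiver and kept as a cold solution in ClCH2CH2Cl
Reagents that add atoms: none
Why: Successive base-induced eliminations of HCl and methanol give the acetylide, which is protonated on aqueous quench; this is the standard preparation of alkoxyethynes from chloroacetaldehyde acetals.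

**Step 5**
Reactants: 6 methyl 2-diazo-4-methylidene-3-oxoheptanoate; 9 methoxyethyne
Product: 14 methyl 4-hydroxy-2-methoxy-6-propylbenzoate, via ester-substituted vinylketene 10 (not isolated), via 4-vinylcyclobutenone 11 (not isolated), via dienylketene 12 (not isolated), via cyclohexadienone tautomer 13 (not isolated)
Conditions: 9 (3 equiv), ClCH2CH2Cl, hν (254 nm, low-pressure Hg lamps, Vycor tube), 10 °C; then sealed tube, 80 °C
Reagents that add atoms: none
Why: Irradiation expels N2 from 6 with Wolff migration of the pent-1-en-2-yl group from the ketone carbon to the diazo carbon, which gives the ester-substituted vinylketene 10; its electrophilic ketene carbon is attacked by the nucleophilic CH carbon of the ynol ether 9, and the (2+2) cycloaddition forms C1'–C2' and C3'–C4' in the 4-vinylcyclobutenone 11. On heating, 11 opens by a reversible 4π electrocyclic reaction to the dienylketene 12, which closes ring B by a thermal disrotatory 6π electrocyclisation between the ketene carbon and the terminal CH2 (C1'–C6', six-membered ring from an all-carbon triene), and 13 enolises to the phenol 14. The closest known reaction type is the Danheiser benzannulation in its photochemical diazo ketone form with alkoxy- and silyloxyalkynes, here extended only by the ester substituent on the diazo carbon. No stereocentre is formed. The step needs regioselectivity in the (2+2) event and alkenyl rather than methoxy migration in the Wolff step: the first follows from the polarisation of the ynol ether, whose oxygen-bearing carbon must end next to the former diazo carbon, so that OMe sits at C3' beside the ester and the free OH at C1'; the second from the preference of a 2-diazo-3-oxo ester to rearrange on its ketone side. An excess of 9 keeps the ketene from acylating the phenol that is formed.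

**Step 6**
Reactants: 15 5-propylresorcinol (5-propylbenzene-1,3-diol)
Product: 16 2,4-dihydroxy-6-propylbenzaldehyde
Conditions: POCl3 (1.2 equiv), DMF, 0 °C to rt; then H2O, 50 °C
Reagents that add atoms: N,N-dimethylformamide, CN(C)C=O; water, O
Why: Vilsmeier–Haack formylation of a 5-alkylresorcinol should occur at C4, para to one hydroxyl and ortho to the other, as with the methyl and pentyl homologues.

**Step 7**
Reactants: 16 2,4-dihydroxy-6-propylbenzaldehyde
Product: 17 2,4-bis(benzyloxy)-6-propylbenzaldehyde
Conditions: BnBr (2.3 equiv), K2CO3 (3 equiv), DMF, 60 °C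
Reagents that add atoms: benzyl bromide, BrCc1ccccc1
Why: Williamson ether synthesis; warming in DMF should be enough to alkylate the hydrogen-bonded ortho hydroxyl as well.

**Step 8**
Reactants: 17 2,4-bis(benzyloxy)-6-propylbenzaldehyde
Product: 18 2,4-bis(benzyloxy)-6-propylbenzoic acid
Conditions: NaClO2, NaH2PO4, 2-methyl-2-butene (excess), t-BuOH/THF/H2O, rt
Reagents that add atoms: sodium chlorite, [Na+].[O-]Cl=O
Why: Pinnick oxidation converts the hindered aryl aldehyde into the acid, and 2-methyl-2-butene traps HOCl so that the electron-rich ring should not be chlorinated.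

**Step 9**
Reactants: 18 2,4-bis(benzyloxy)-6-propylbenzoic acid; 14 methyl 4-hydroxy-2-methoxy-6-propylbenzoate
Product: 20 3-methoxy-4-(methoxycarbonyl)-5-propylphenyl 2,4-bis(benzyloxy)-6-propylbenzoate, via 2,4-bis(benzyloxy)-6-propylbenzoyl chloride 19 (not isolated)
Conditions: (COCl)2 (1.5 equiv), DMF (cat.), CH2Cl2, 0 °C to rt, evaporated; then 14, Et3N, DMAP (cat.), CH2Cl2, 0 °C to rt
Reagents that add atoms: none
Why: Acid chloride formation followed by DMAP-catalysed acyl transfer to the phenol is a standard depside-forming esterification, and the C1' hydroxyl is the only free nucleophile in 14.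

**Step 10**
Reactants: 20 3-methoxy-4-(methoxycarbonyl)-5-propylphenyl 2,4-bis(benzyloxy)-6-propylbenzoate
Product: 21 methyl 4-[(2,4-dihydroxy-6-propylbenzoyl)oxy]-2-methoxy-6-propylbenzoate (target)
Conditions: H2 (1 atm), 10% Pd/C, EtOAc, rt
Reagents that add atoms: none
Why: Hydrogenolysis of the two benzyl aryl ethers is neutral and should leave the aryl ester, the methyl ester and the methyl ether untouched.

**Compound list**
1 | 2-methylidenepentanoic acid | C=C(CCC)C(=O)O | starting material
2 | 2-methylidenepentanoyl chloride | C=C(CCC)C(=O)Cl | intermediate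
3 | methyl acetate | CC(=O)OC | starting material
4 | lithium enolate of methyl acetate (lithium 1-methoxyethenolate) | [Li+].[O-]C(=C)OC | intermediate (not isolated)
5 | methyl 4-methylidene-3-oxoheptanoate | C=C(CCC)C(=O)CC(=O)OC | intermediate
6 | methyl 2-diazo-4-methylidene-3-oxoheptanoate | C=C(CCC)C(=O)C(=[N+]=[N-])C(=O)OC | intermediate
7 | 2-chloro-1,1-dimethoxyethane | COC(CCl)OC | starting material
8 | sodium methoxyethynide | [Na+].[C-]#COC | intermediate (not isolated)
9 | methoxyethyne | C#COC | intermediate
10 | methyl 3-methylidene-2-(oxomethylidene)hexanoate (vinylketene) | C=C(CCC)C(=C=O)C(=O)OC | intermediate (not isolated)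
11 | methyl 2-methoxy-4-oxo-1-(pent-1-en-2-yl)cyclobut-2-ene-1-carboxylate (racemic) | C=C(CCC)C1(C(=O)OC)C(OC)=CC1=O | intermediate (not isolated)
12 | methyl (2Z)-3-methoxy-5-oxo-2-(pent-1-en-2-yl)penta-2,4-dienoate (dienylketene) | COC(=O)/C(C(=C)CCC)=C(\OC)C=C=O | intermediate (not isolated)
13 | methyl 6-methoxy-4-oxo-2-propylcyclohexa-1,5-diene-1-carboxylate | CCCC1=C(C(=O)OC)C(OC)=CC(=O)C1 | intermediate (not isolated)
14 | methyl 4-hydroxy-2-methoxy-6-propylbenzoate | CCCc1cc(O)cc(OC)c1C(=O)OC | intermediate
15 | 5-propylresorcinol | CCCc1cc(O)cc(O)c1 | starting material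
16 | 2,4-dihydroxy-6-propylbenzaldehyde | CCCc1cc(O)cc(O)c1C=O | intermediate
17 | 2,4-bis(benzyloxy)-6-propylbenzaldehyde | CCCc1cc(OCc2ccccc2)cc(OCc2ccccc2)c1C=O | intermediate
18 | 2,4-bis(benzyloxy)-6-propylbenzoic acid | CCCc1cc(OCc2ccccc2)cc(OCc2ccccc2)c1C(=O)O | intermediate
19 | 2,4-bis(benzyloxy)-6-propylbenzoyl chloride | CCCc1cc(OCc2ccccc2)cc(OCc2ccccc2)c1C(=O)Cl | intermediate (not isolated)
20 | 3-methoxy-4-(methoxycarbonyl)-5-propylphenyl 2,4-bis(benzyloxy)-6-propylbenzoate | CCCc1cc(OCc2ccccc2)cc(OCc2ccccc2)c1C(=O)Oc1cc(CCC)c(C(=O)OC)c(OC)c1 | intermediate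
21 | methyl 4-[(2,4-dihydroxy-6-propylbenzoyl)oxy]-2-methoxy-6-propylbenzoate | CCCc1cc(O)cc(O)c1C(=O)Oc1cc(CCC)c(C(=O)OC)c(OC)c1 | target

**Step count and risks**
Total step count: 10. Longest linear sequence: 6 steps (steps 1, 2, 3, 5, 9, 10, from 2-methylidenepentanoic acid).

Steps most likely to fail:

1. Step 5. The ester stabilises the dipolar intermediate formed when the ynol ether attacks the ketene, so closure through the ester carbonyl oxygen in a (4+2) sense may compete with cyclobutenone formation. Methoxy migration in the Wolff step, or acylation of the product phenol by the ketene, may also divert material. The fallback gives up the annulation and differentiates the two oxygens of ring A's own aldehyde precursor by classical means. It sets out from 16. Benzylation at the non-chelated 4-hydroxyl (BnBr, KHCO3, DMF) should give 4-(benzyloxy)-2-hydroxy-6-propylbenzaldehyde F1. Methylation of the chelated hydroxyl (MeI, K2CO3, DMF) gives 4-(benzyloxy)-2-methoxy-6-propylbenzaldehyde F2. Pinnick oxidation gives 4-(benzyloxy)-2-methoxy-6-propylbenzoic acid F3. Esterification (MeI, K2CO3, DMF) gives methyl 4-(benzyloxy)-2-methoxy-6-propylbenzoate F4, and hydrogenolysis (H2, Pd/C) returns to the route at 14.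

2. Step 2. Conjugate addition of the enolate to the β-unsubstituted acryloyl unit, double acylation, or self-condensation of the α-methylene keto ester during isolation may erode the Claisen product. The fallback carries the carbonyl at the aldehyde oxidation level and never handles the free keto ester. It sets out from 1. Reduction (LiAlH4, Et2O, 0 °C) gives 2-methylidenepentan-1-ol F5, and MnO2 oxidation gives 2-methylidenepentanal F6. Addition of lithiated methyl diazoacetate (LiN(iPr)2, THF, −78 °C) gives racemic methyl 2-diazo-3-hydroxy-4-methylideneheptanoate F7. Oxidation with 2-iodoxybenzoic acid in DMSO returns to the route at 6, so that step 3 is also bypassed.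

3. Step 9. Acyl transfer from the doubly ortho-substituted aroyl chloride to a phenol deactivated by the para ester may be slow, so that hydrolysis or loss of a benzyl group competes. The fallback leaves the addition–elimination pathway. It sets out from 18 and 14, which are combined with trifluoroacetic anhydride in toluene at rt. The mixed anhydride 2,4-bis(benzyloxy)-6-propylbenzoic trifluoroacetic anhydride F8 should ionise to a linear aroylium ion that is insensitive to the ortho substituents and acylates 14, returning to the route at 20.

**Further compounds**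
F1 | step 5 | 4-(benzyloxy)-2-hydroxy-6-propylbenzaldehyde | CCCc1cc(OCc2ccccc2)cc(O)c1C=O
F2 | step 5 | 4-(benzyloxy)-2-methoxy-6-propylbenzaldehyde | CCCc1cc(OCc2ccccc2)cc(OC)c1C=O
F3 | step 5 | 4-(benzyloxy)-2-methoxy-6-propylbenzoic acid | CCCc1cc(OCc2ccccc2)cc(OC)c1C(=O)O
F4 | step 5 | methyl 4-(benzyloxy)-2-methoxy-6-propylbenzoate | CCCc1cc(OCc2ccccc2)cc(OC)c1C(=O)OC
F5 | step 2 | 2-methylidenepentan-1-ol | C=C(CCC)CO
F6 | step 2 | 2-methylidenepentanal | C=C(CCC)C=O
F7 | step 2 | methyl 2-diazo-3-hydroxy-4-methylideneheptanoate (racemic) | C=C(CCC)C(O)C(=[N+]=[N-])C(=O)OC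
F8 | step 9 | 2,4-bis(benzyloxy)-6-propylbenzoic trifluoroacetic anhydride | CCCc1cc(OCc2ccccc2)cc(OCc2ccccc2)c1C(=O)OC(=O)C(F)(F)F
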